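**Plan**

Cuts: the O4'–benzyl bond is cut first. Then the three bonds that build ring C are cut: O1–C2, O1–C8a and C4–C4a. This leaves 3,5-dimethoxybenzyne (ring A) and a 3-arylpropiolic acid that carries ring B, C2, C3, C4 and both oxygens of ring C.
Enabling feature: O1 and the carbonyl carbon C4 sit on the vicinal ring A carbons C8a and C4a. The C5 methoxy group flanks C4a, and the C7 methoxy group is para to C4a and meta to C8a. This is the pattern obtained when a carboxylate oxygen and its own acyl carbon are delivered across the triple bond of 3,5-dimethoxybenzyne.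
Forward order: rings A and B are bought as phenols. Ring A becomes a silylaryl triflate (steps 1–3) and ring B becomes the propiolic acid (steps 4–8). Step 9 joins the two and builds ring C, the only ring made, and step 10 frees the 4'-phenol.
Stereochemistry: the target has no stereocentre, no hindered axis and no configurable double bond, so nothing has to be set.

Key step: step 9

Remark: 3,5-dimethoxyphenol, 2,5-dimethoxyphenol and trimethylsilylacetylene are taken as purchasable.

Step 1
Reactants: 1 3,5-dimethoxyphenol
Product: 2 3,5-dimethoxyphenyl N-isopropylcarbamate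
Conditions: i-PrNCO, Et3N (cat.), CH2Cl2, rt
Reagents that add atoms: isopropyl isocyanate, CC(C)N=C=O
Why: Amine-catalysed addition of the phenol O–H to the isocyanate (O-carbamoylation) should give the secondary aryl carbamate, which is the strongest ortho-directing group on the ring and can be removed later under mild base.

Step 2
Reactants: 2 3,5-dimethoxyphenyl N-isopropylcarbamate
Product: 6 3,5-dimethoxy-2-(trimethylsilyl)phenyl N-isopropylcarbamate, via N-silyl carbamate 3 (not isolated), via aryllithium 4 (not isolated), via bis-silyl carbamate 5 (not isolated)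
Conditions: TBSOTf, TMEDA, Et2O, 0 °C to rt; n-BuLi (2.2 equiv), TMEDA, −78 °C; TMSCl, −78 °C to rt; brief cold aq. NaHSO4 work-up
Reagents that add atoms: tert-butyldimethylsilyl triflate, CC(C)(C)[Si](C)(C)OS(=O)(=O)C(F)(F)F (N-silyl group of 3, 4 and 5 only); n-butyllithium, [Li]CCCC (lithium of 4 only); chlorotrimethylsilane, C[Si](C)(C)Cl (C-silyl group of 5 and 6)
Why: Directed ortho-metalation after transient N-silylation: the O-carbamate and the meta methoxy group cooperate to place lithium on the carbon between them rather than between the two weaker methoxy donors, −78 °C holds back the anionic ortho-Fries shift, TMSCl traps the anion, and the acidic work-up removes only the labile N-silyl group.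

Step 3
Reactants: 6 3,5-dimethoxy-2-(trimethylsilyl)phenyl N-isopropylcarbamate
Product: 8 3,5-dimethoxy-2-(trimethylsilyl)phenyl trifluoromethanesulfonate, via silylphenol 7 (not isolated)
Conditions: DBU, Et2NH, MeCN, 40 °C; then PhNTf2, rt
Reagents that add atoms: N-phenylbis(trifluoromethanesulfonimide), O=S(=O)(N(c1ccccc1)S(=O)(=O)C(F)(F)F)C(F)(F)F
Why: DBU induces E1cB loss of isopropyl isocyanate from the N–H carbamate, diethylamine scavenges it as a urea, and the phenoxide of 7 is O-sulfonylated in the same flask, so the electron-rich arylsilane never meets acid that could cause ipso-protodesilylation.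

Step 4
Reactants: 9 2,5-dimethoxyphenol
Product: 10 2-(benzyloxy)-1,4-dimethoxybenzene
Conditions: BnBr, K2CO3, DMF, rt
Reagents that add atoms: benzyl bromide, BrCc1ccccc1
Why: Williamson ether synthesis on the only acidic O–H masks the future 4'-phenol as an ether that tolerates organolithium, fluoride and aryne conditions.

Step 5
Reactants: 10 2-(benzyloxy)-1,4-dimethoxybenzene
Product: 11 1-(benzyloxy)-4-iodo-2,5-dimethoxybenzene
Conditions: NIS, TFA (cat.), MeCN, 0 °C to rt, dark
Reagents that add atoms: N-iodosuccinimide, O=C1CCC(=O)N1I
Why: Electrophilic aromatic iodination of a 1,2,4-trialkoxybenzene should go to the carbon para to the benzyloxy and ortho to a methoxy group, because the other doubly activated site is wedged between two alkoxy groups and the third site is activated by only one donor.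

Step 6
Reactants: 11 1-(benzyloxy)-4-iodo-2,5-dimethoxybenzene; 12 trimethylsilylacetylene
Product: 13 {[4-(benzyloxy)-2,5-dimethoxyphenyl]ethynyl}trimethylsilane
Conditions: PdCl2(PPh3)2 (cat.), CuI (cat.), Et3N, THF, 40 °C, degassed
Reagents that add atoms: none
Why: Sonogashira coupling (oxidative addition of the aryl iodide to zerovalent palladium, transmetalation from the copper acetylide, reductive elimination) forms the aryl–alkynyl bond, and an iodide is reactive enough even on this electron-rich, ortho-substituted ring.

Step 7
Reactants: 13 {[4-(benzyloxy)-2,5-dimethoxyphenyl]ethynyl}trimethylsilane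
Product: 14 1-(benzyloxy)-4-ethynyl-2,5-dimethoxybenzene
Conditions: K2CO3 (cat.), MeOH–CH2Cl2, rt
Reagents that add atoms: none
Why: Base-catalysed methanolysis of the alkynyl C–Si bond (protiodesilylation) is selective for the sp-bound silicon and leaves all ethers untouched.

Step 8
Reactants: 14 1-(benzyloxy)-4-ethynyl-2,5-dimethoxybenzene
Product: 16 3-[4-(benzyloxy)-2,5-dimethoxyphenyl]propiolic acid, via lithium acetylide 15 (not isolated)
Conditions: n-BuLi (1.05 equiv), THF, −78 °C; dry CO2, −78 to 0 °C; cold 1 M HCl
Reagents that add atoms: n-butyllithium, [Li]CCCC (lithium of 15 only); carbon dioxide, O=C=O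
Why: The alkyne C–H is by far the most acidic site, so one equivalent of base gives only the acetylide, whose carboxylation with CO2 and cold acidification should deliver the acid without ring lithiation or decarboxylation.

Step 9
Reactants: 8 3,5-dimethoxy-2-(trimethylsilyl)phenyl trifluoromethanesulfonate; 16 3-[4-(benzyloxy)-2,5-dimethoxyphenyl]propiolic acid
Product: 19 2-[4-(benzyloxy)-2,5-dimethoxyphenyl]-5,7-dimethoxy-4H-chromen-4-one, via aryne 17 (not isolated), via hydroxyaryl ynone 18 (not isolated)
Conditions: 8 (1.5 equiv), CsF (4 equiv), THF (high dilution), 125 °C, sealed vessel; K2CO3, acetone, reflux on the crude material only if 18 is still present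
Reagents that add atoms: none
Why: Fluoride attack on silicon with loss of triflate converts 8 into 3,5-dimethoxybenzyne 17, and the caesium carboxylate of 16 adds through oxygen to the aryne carbon that has a C–H neighbour (future C8a, O1–C8a bond), so that the negative charge develops on the carbon next to the methoxy group (future C4a). This aryl anion adds to the ester carbonyl close by to give a four-membered benzoxete alkoxide, whose collapse moves the acyl group from O to C (anionic ortho-Fries type, C4–C4a bond); overall the aryne is inserted into the C–O bond of the acid and the phenoxide of ynone 18 is released. Ring C, the only ring formed, then closes by 6-endo-dig oxa-Michael addition of that phenoxide to the aryl-bearing alkyne carbon (O1–C2 bond), followed by protonation at C3. The closest known reaction type is the intermolecular C–O insertion of carboxylic acids into arynes made from silylaryl triflates, which gives ortho-hydroxyaryl ketones and continues to flavones when the acid is an arylpropiolic acid. Three selectivities are needed: the sense of addition is set by the σ-withdrawing methoxy group next to the triple bond, which distorts the aryne so that the far terminus is the more electrophilic one and overrides the weak opposing bias of the remote methoxy group; acyl transfer rather than protonation of the aryl anion is favoured by high dilution and high temperature in THF; and 6-endo rather than 5-exo closure is favoured by the polarisation of the ynone in an aprotic medium. No stereocentre is created, and the benzyl ether keeps O4' from acting as a competing aryne trap.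

Step 10
Reactants: 19 2-[4-(benzyloxy)-2,5-dimethoxyphenyl]-5,7-dimethoxy-4H-chromen-4-one
Product: 20 2-(4-hydroxy-2,5-dimethoxyphenyl)-5,7-dimethoxy-4H-chromen-4-one (target CNP0284525.0)
Conditions: H2 (1 atm), 10% Pd/C, EtOAc–MeOH, rt, stopped when 19 is consumed
Reagents that add atoms: none
Why: Heterogeneous catalytic hydrogenolysis should cleave the benzylic C–O bond faster than it saturates the vinylogous-ester C2–C3 double bond of the chromone, and the four methyl ethers are inert, so the free 4'-phenol of the target should result.

**Compound list**

1 | 3,5-dimethoxyphenol | COc1cc(O)cc(OC)c1 | starting material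
2 | 3,5-dimethoxyphenyl N-isopropylcarbamate | COc1cc(OC)cc(OC(=O)NC(C)C)c1 | intermediate
3 | 3,5-dimethoxyphenyl N-(tert-butyldimethylsilyl)-N-isopropylcarbamate | COc1cc(OC)cc(OC(=O)N(C(C)C)[Si](C)(C)C(C)(C)C)c1 | intermediate
4 | 2-lithio-3,5-dimethoxyphenyl N-(tert-butyldimethylsilyl)-N-isopropylcarbamate | COc1cc(OC)c([Li])c(OC(=O)N(C(C)C)[Si](C)(C)C(C)(C)C)c1 | intermediate
5 | 3,5-dimethoxy-2-(trimethylsilyl)phenyl N-(tert-butyldimethylsilyl)-N-isopropylcarbamate | COc1cc(OC)c([Si](C)(C)C)c(OC(=O)N(C(C)C)[Si](C)(C)C(C)(C)C)c1 | intermediate
6 | 3,5-dimethoxy-2-(trimethylsilyl)phenyl N-isopropylcarbamate | COc1cc(OC)c([Si](C)(C)C)c(OC(=O)NC(C)C)c1 | intermediate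
7 | 3,5-dimethoxy-2-(trimethylsilyl)phenol | COc1cc(O)c([Si](C)(C)C)c(OC)c1 | intermediate
8 | 3,5-dimethoxy-2-(trimethylsilyl)phenyl trifluoromethanesulfonate | COc1cc(OC)c([Si](C)(C)C)c(OS(=O)(=O)C(F)(F)F)c1 | intermediate
9 | 2,5-dimethoxyphenol | COc1ccc(OC)c(O)c1 | starting material
10 | 2-(benzyloxy)-1,4-dimethoxybenzene | COc1ccc(OC)c(OCc2ccccc2)c1 | intermediate
11 | 1-(benzyloxy)-4-iodo-2,5-dimethoxybenzene | COc1cc(OCc2ccccc2)c(OC)cc1I | intermediate
12 | trimethylsilylacetylene | C#C[Si](C)(C)C | starting material
13 | {[4-(benzyloxy)-2,5-dimethoxyphenyl]ethynyl}trimethylsilane | COc1cc(OCc2ccccc2)c(OC)cc1C#C[Si](C)(C)C | intermediate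
14 | 1-(benzyloxy)-4-ethynyl-2,5-dimethoxybenzene | COc1cc(OCc2ccccc2)c(OC)cc1C#C | intermediate
15 | lithium [4-(benzyloxy)-2,5-dimethoxyphenyl]acetylide | COc1cc(OCc2ccccc2)c(OC)cc1C#C[Li] | intermediate
16 | 3-[4-(benzyloxy)-2,5-dimethoxyphenyl]propiolic acid | COc1cc(OCc2ccccc2)c(OC)cc1C#CC(=O)O | intermediate
17 | 3,5-dimethoxybenzyne (1,2-didehydro-3,5-dimethoxybenzene) | COC1=CC(OC)=CC#C1 | intermediate
18 | 3-[4-(benzyloxy)-2,5-dimethoxyphenyl]-1-(2-hydroxy-4,6-dimethoxyphenyl)prop-2-yn-1-one | COc1cc(O)c(C(=O)C#Cc2cc(OC)c(OCc3ccccc3)cc2OC)c(OC)c1 | intermediate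
19 | 2-[4-(benzyloxy)-2,5-dimethoxyphenyl]-5,7-dimethoxy-4H-chromen-4-one | COc1cc(OC)c2c(=O)cc(-c3cc(OC)c(OCc4ccccc4)cc3OC)oc2c1 | intermediate
20 | 2-(4-hydroxy-2,5-dimethoxyphenyl)-5,7-dimethoxy-4H-chromen-4-one | COc1cc(OC)c2c(=O)cc(-c3cc(OC)c(O)cc3OC)oc2c1 | target

Total step count: 10 (3 for the ring A fragment, 5 for the ring B fragment, 2 after convergence).
Longest linear sequence: 7 steps (steps 4–10, from 9 to 20).

**Steps most likely to fail**

Step 9. The aryl anion may be protonated before the acyl group has shifted, so that the sequence stops at simple O-arylation. The electron-rich propiolate may lose CO2 at 125 °C. Part of the phenoxide may close in the 5-exo sense. The fallback sets out from 10 and comes back to the route at 19, building ring C by the chalcone route instead of the aryne route. Vilsmeier–Haack formylation of 10 (POCl3, DMF) para to the benzyloxy group should give 4-(benzyloxy)-2,5-dimethoxybenzaldehyde F1. Claisen–Schmidt condensation of F1 with purchased 2'-hydroxy-4',6'-dimethoxyacetophenone (KOH, EtOH, rt) should give the (E)-2'-hydroxychalcone F2. Oxidative cyclisation of F2 with catalytic I2 in DMSO at about 120 °C should close the pyranone and deliver 19.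

Step 2. Metalation may stray to the position between the two methoxy groups. The carbamoyl group may migrate (anionic ortho-Fries) before the chlorosilane arrives. The new aryl C–Si bond may suffer ipso-protonation in the acidic work-up. The fallback sets out from 1 and comes back at 7, replacing C–H lithiation by halogen–metal exchange and silyl migration. Low-temperature bromination of 1 (NBS, CH2Cl2) with removal of the para isomer should give 2-bromo-3,5-dimethoxyphenol F3. O-Silylation of F3 with hexamethyldisilazane should give (2-bromo-3,5-dimethoxyphenoxy)trimethylsilane F4. Treatment of F4 with n-BuLi in THF at −78 °C should give the 2-lithio silyl ether F5. F5 should undergo 1,3 O-to-C silyl shift (retro-Brook rearrangement) to the lithium phenoxide of 7. This phenoxide is triflated in the same flask with Tf2O to give 8.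

Step 10. The C2–C3 double bond of ring C may be saturated in competition with O–benzyl cleavage, or the hydrogenolysis may stall on a poisoned catalyst. The fallback sets out from 19 and comes back at 20, replacing reduction by acidolysis. Trifluoroacetic acid with pentamethylbenzene as cation scavenger (rt to 40 °C) should remove the benzyl group as a benzyl cation that the scavenger intercepts. The double bond and the methyl ethers, including the one peri to the carbonyl that boron halides would attack, should stay untouched. No new isolated compound lies on this path.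

**Further compounds**

F1 | step 9 | 4-(benzyloxy)-2,5-dimethoxybenzaldehyde | COc1cc(OCc2ccccc2)c(OC)cc1C=O
F2 | step 9 | (E)-3-[4-(benzyloxy)-2,5-dimethoxyphenyl]-1-(2-hydroxy-4,6-dimethoxyphenyl)prop-2-en-1-one | COc1cc(O)c(C(=O)/C=C/c2cc(OC)c(OCc3ccccc3)cc2OC)c(OC)c1
F3 | step 2 | 2-bromo-3,5-dimethoxyphenol | COc1cc(O)c(Br)c(OC)c1
F4 | step 2 | (2-bromo-3,5-dimethoxyphenoxy)trimethylsilane | COc1cc(O[Si](C)(C)C)c(Br)c(OC)c1
F5 | step 2 | (2-lithio-3,5-dimethoxyphenoxy)trimethylsilane | COc1cc(O[Si](C)(C)C)c([Li])c(OC)c1
F0 | step 10 | none | none
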